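**Retrosynthetic overview**
1. The two catechol benzyl ethers come off last. Before that, the catechol ring is attached to C4 of the butenolide by Suzuki–Miyaura coupling of a C4 enol triflate.
2. The butenolide ring (O1, C2 lactone carbonyl, C3 bearing OMe, C4, quaternary C5) is cut at C2–C3 and at O1–C5. The piece that falls out is CO2 and the rest is an acyclic (S)-2-chloro-2-(arylmethyl)-4-methoxyacetoacetate. One carboxylation/lactonisation cascade joins them to a 3-methoxytetronic acid, with C5 set by inversion.
3. Enabling feature: O1–C2(=O) is one CO2 unit bridging C3 and C5, and C4, the ring atom between them, can be carried as a ketone. That ketone acidifies the MeO-bearing C3–H and, with the ester on C5, leaves C5–Cl open to SN2 but closed to ionisation. Its oxygen is later exchanged for the aryl ring.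
4. The chloride comes from enantioselective chlorination of the keto ester made by reductive Knoevenagel alkylation of methyl 4-methoxyacetoacetate with (R)-3-hydroxy-2,2-dimethylchroman-6-carbaldehyde. That aldehyde comes from a commercial cyanochromene by Jacobsen epoxidation, benzylic hydrogenolysis and nitrile reduction.
5. Ring order: the benzopyran is bought and only oxidised, the butenolide ring is formed in the key step, and the catechol ring is coupled on afterwards.

Key step: step 6

Assumption: butenolide locants are O1, C2 (lactone C=O), C3 (OMe), C4 (aryl), C5 (quaternary); the target is R at C5 and R at the chroman carbinol carbon; the hand of the ligand in step 5 that leads to the (S)-chloride would be fixed by one correlation experiment.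

Step 1
Reactants: 1 2,2-dimethyl-2H-chromene-6-carbonitrile
Product: 2 (3R,4R)-3,4-epoxy-2,2-dimethylchroman-6-carbonitrile
Conditions: (R,R)-Jacobsen catalyst [(R,R)-N,N'-bis(3,5-di-tert-butylsalicylidene)cyclohexane-1,2-diaminato]MnCl (4 mol%), 4-phenylpyridine N-oxide (cat.), aq. NaOCl (pH 11.3), CH2Cl2, 0 °C
Reagents that add atoms: sodium hypochlorite, [Na+].[O-]Cl
Why: Jacobsen epoxidation; cis-configured, aryl-conjugated 2,2-dimethylchromenes are the best substrate class for this oxygen transfer, and the (R,R)-catalyst is expected to give the (3R,4R)-epoxide, which sets the carbinol stereocentre of the target.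

Step 2
Reactants: 2 (3R,4R)-3,4-epoxy-2,2-dimethylchroman-6-carbonitrile
Product: 3 (3R)-3-hydroxy-2,2-dimethylchroman-6-carbonitrile
Conditions: H2 (1 atm), Pd/C (10 wt%), EtOAc, 25 °C, stopped after one equivalent of H2
Reagents that add atoms: none
Why: Heterogeneous hydrogenolysis of an aryl epoxide cleaves only the benzylic C4–O bond, so C3 keeps its oxygen and its R configuration, while the aryl nitrile should be reduced much more slowly under neutral conditions.

Step 3
Reactants: 3 (3R)-3-hydroxy-2,2-dimethylchroman-6-carbonitrile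
Product: 4 (3R)-3-hydroxy-2,2-dimethylchroman-6-carbaldehyde
Conditions: i-Bu2AlH (2.5 equiv), CH2Cl2, −78 °C; then 1 M HCl, 0 °C
Reagents that add atoms: water, O
Why: Partial reduction of an aryl nitrile with i-Bu2AlH stops at the N-aluminoimine, which is hydrolysed to the aldehyde on work-up; the first equivalent is consumed by the hydroxyl group and the stereocentre is untouched.

Step 4
Reactants: 4 (3R)-3-hydroxy-2,2-dimethylchroman-6-carbaldehyde; 5 methyl 4-methoxy-3-oxobutanoate
Product: 7 methyl 2-{[(3R)-3-hydroxy-2,2-dimethylchroman-6-yl]methyl}-4-methoxy-3-oxobutanoate, via benzylidene keto ester 6 (not isolated)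
Conditions: piperidine (0.1 equiv), AcOH (0.1 equiv), 4 Å MS, toluene, 80 °C; then EtOAc, Pd/C (10 wt%), H2 (1 atm), 25 °C, same flask
Reagents that add atoms: none
Why: Knoevenagel condensation at the doubly activated CH2 of 5 followed by hydrogenation of the electron-poor alkene is the classical reductive alkylation of a beta-keto ester and avoids a labile 4-alkoxybenzyl halide; the new CH centre is configurationally labile and is fixed only in step 5.

Step 5
Reactants: 7 methyl 2-{[(3R)-3-hydroxy-2,2-dimethylchroman-6-yl]methyl}-4-methoxy-3-oxobutanoate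
Product: 8 methyl (2S)-2-chloro-2-{[(3R)-3-hydroxy-2,2-dimethylchroman-6-yl]methyl}-4-methoxy-3-oxobutanoate
Conditions: Cu(OTf)2 (10 mol%), chiral spiro pyridine-oxazoline ligand (SPYMOX, 12 mol%), NCS (1.1 equiv), 4 Å MS, toluene, 0 °C
Reagents that add atoms: N-chlorosuccinimide, O=C1CCC(=O)N1Cl
Why: Catalytic enantioselective alpha-chlorination of a beta-keto ester; the two carbonyl oxygens bind the chiral divalent copper centre as a planar enolate chelate, the ligand shields one face and NCS delivers chlorine to the other, which sets the S configuration at the future C5.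

Step 6
Reactants: 8 methyl (2S)-2-chloro-2-{[(3R)-3-hydroxy-2,2-dimethylchroman-6-yl]methyl}-4-methoxy-3-oxobutanoate; 9 carbon dioxide
Product: 11 methyl (2R)-3-hydroxy-2-{[(3R)-3-hydroxy-2,2-dimethylchroman-6-yl]methyl}-4-methoxy-5-oxo-2,5-dihydrofuran-2-carboxylate, via chloro keto carboxylate 10 (not isolated)
Conditions: CO2 (1.0 MPa), DBU (3 equiv), dry MeCN, 0 to 25 °C; then 1 M HCl
Reagents that add atoms: none
Why: Proposed new method: DBU removes a proton from C3, the only enolisable position of 8 because C5 is fully substituted, and the enolate adds to CO2 to form C2–C3 and give carboxylate 10, whose oxygen then displaces chloride from C5 to form O1–C5. The butenolide ring thus closes by a 5-exo-tet SN2 lactonisation, and loss of chloride followed by deprotonation of 11 to its delocalised tetronate anion makes the otherwise reversible carboxylation irreversible; an enol carbonate formed by O-carboxylation should drain to the same tetronate through the alkylidene cyclic carbonate, a base-induced rearrangement that is known. The closest known reaction types are the amidine-mediated carboxylation of ketone enolates with CO2 in which the new carboxylate is trapped by a tethered alkyne, the classical closure of gamma-halo acetoacetates to tetronic acids, and the invertive displacement of tertiary alpha-chloro beta-keto esters by azide, thiolate or fluoride. C5 is controlled by the substrate: backside attack turns the (S)-chloride into the (R)-lactone, and ionisation that would erode this is disfavoured because a cation at C5 would sit between a ketone and an ester carbonyl. The step needs carboxylation and lactonisation to outrun E2 loss of HCl towards the benzylic CH2, Favorskii closure from C3 to C5 and chlorine transfer to the enolate; CO2 pressure keeps free enolate and free amidine low, chloride is a reluctant partner for E2 and for halogen transfer, and the closure is intramolecular. The free chromanol should only form a labile alkyl carbonate salt that reverts on acidification.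

Step 7
Reactants: 11 methyl (2R)-3-hydroxy-2-{[(3R)-3-hydroxy-2,2-dimethylchroman-6-yl]methyl}-4-methoxy-5-oxo-2,5-dihydrofuran-2-carboxylate
Product: 12 methyl (2R)-2-{[(3R)-3-hydroxy-2,2-dimethylchroman-6-yl]methyl}-4-methoxy-5-oxo-3-(trifluoromethylsulfonyloxy)-2,5-dihydrofuran-2-carboxylate
Conditions: PhNTf2 (1.1 equiv), Et3N (1.5 equiv), CH2Cl2, 0 to 25 °C
Reagents that add atoms: N-phenylbis(trifluoromethanesulfonimide), O=S(=O)(N(c1ccccc1)S(=O)(=O)C(F)(F)F)C(F)(F)F
Why: Enol triflate formation; only the acidic C4–OH of the tetronic acid is ionised by Et3N and sulfonylated by the mild triflyl donor, whereas the neutral, hindered secondary alcohol should not react, and no stereocentre is touched.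

Step 8
Reactants: 13 1,2-bis(benzyloxy)-4-bromobenzene
Product: 14 2-[3,4-bis(benzyloxy)phenyl]-4,4,5,5-tetramethyl-1,3,2-dioxaborolane
Conditions: B2pin2 (1.1 equiv), PdCl2(dppf) (3 mol%), KOAc (3 equiv), 1,4-dioxane, 85 °C
Reagents that add atoms: bis(pinacolato)diboron, CC1(C)OB(OC1(C)C)B1OC(C)(C)C(C)(C)O1
Why: Miyaura borylation of an aryl bromide under weakly basic conditions, to which benzyl ethers are inert.

Step 9
Reactants: 12 methyl (2R)-2-{[(3R)-3-hydroxy-2,2-dimethylchroman-6-yl]methyl}-4-methoxy-5-oxo-3-(trifluoromethylsulfonyloxy)-2,5-dihydrofuran-2-carboxylate; 14 2-[3,4-bis(benzyloxy)phenyl]-4,4,5,5-tetramethyl-1,3,2-dioxaborolane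
Product: 15 methyl (2R)-3-[3,4-bis(benzyloxy)phenyl]-2-{[(3R)-3-hydroxy-2,2-dimethylchroman-6-yl]methyl}-4-methoxy-5-oxo-2,5-dihydrofuran-2-carboxylate
Conditions: Pd(OAc)2 (5 mol%), SPhos (10 mol%), K3PO4 (2 equiv), toluene/H2O 10:1, 60 °C
Reagents that add atoms: none
Why: Suzuki–Miyaura coupling of an electron-poor tetronate enol triflate is an established entry to 4-aryl butenolides; the bulky electron-rich biaryl phosphine should cope with the flanking quaternary C5 and C3 methoxy group, and C5 carries no hydrogen and cannot epimerise.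

Step 10
Reactants: 15 methyl (2R)-3-[3,4-bis(benzyloxy)phenyl]-2-{[(3R)-3-hydroxy-2,2-dimethylchroman-6-yl]methyl}-4-methoxy-5-oxo-2,5-dihydrofuran-2-carboxylate
Product: 16 methyl (2R)-3-(3,4-dihydroxyphenyl)-2-{[(3R)-3-hydroxy-2,2-dimethylchroman-6-yl]methyl}-4-methoxy-5-oxo-2,5-dihydrofuran-2-carboxylate
Conditions: H2 (1 atm), Pd/C (10 wt%), EtOAc/MeOH, 25 °C, work-up under argon
Reagents that add atoms: none
Why: Hydrogenolysis of two aryl benzyl ethers should be fast compared with attack on the tetrasubstituted, conjugated C3=C4 bond or on the hindered C5–O1 bond, and it frees the catechol under neutral conditions with both stereocentres untouched.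

**Compound list**
1 | 2,2-dimethyl-2H-chromene-6-carbonitrile | CC1(C)C=Cc2cc(C#N)ccc2O1 | starting material
2 | (3R,4R)-3,4-epoxy-2,2-dimethylchroman-6-carbonitrile | N#Cc1ccc2OC(C)(C)[C@@H]3O[C@@H]3c2c1 | intermediate
3 | (3R)-3-hydroxy-2,2-dimethylchroman-6-carbonitrile | N#Cc1ccc2c(c1)C[C@@H](O)C(C)(C)O2 | intermediate
4 | (3R)-3-hydroxy-2,2-dimethylchroman-6-carbaldehyde | O=Cc1ccc2c(c1)C[C@@H](O)C(C)(C)O2 | intermediate
5 | methyl 4-methoxy-3-oxobutanoate | COCC(=O)CC(=O)OC | starting material
6 | methyl 2-{[(3R)-3-hydroxy-2,2-dimethylchroman-6-yl]methylidene}-4-methoxy-3-oxobutanoate (E/Z mixture, not isolated) | COCC(=O)C(=Cc1ccc2c(c1)C[C@@H](O)C(C)(C)O2)C(=O)OC | intermediate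
7 | methyl 2-{[(3R)-3-hydroxy-2,2-dimethylchroman-6-yl]methyl}-4-methoxy-3-oxobutanoate (C2 epimers, interconverting) | COCC(=O)C(Cc1ccc2c(c1)C[C@@H](O)C(C)(C)O2)C(=O)OC | intermediate
8 | methyl (2S)-2-chloro-2-{[(3R)-3-hydroxy-2,2-dimethylchroman-6-yl]methyl}-4-methoxy-3-oxobutanoate | COCC(=O)[C@@](Cl)(Cc1ccc2c(c1)C[C@@H](O)C(C)(C)O2)C(=O)OC | intermediate
9 | carbon dioxide | O=C=O | starting material
10 | (4S)-4-chloro-5-[(3R)-3-hydroxy-2,2-dimethylchroman-6-yl]-2-methoxy-4-(methoxycarbonyl)-3-oxopentanoic acid (present as its DBU-H carboxylate, C2 epimers, not isolated) | OC(=O)C(OC)C(=O)[C@@](Cl)(Cc1ccc2c(c1)C[C@@H](O)C(C)(C)O2)C(=O)OC | intermediate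
11 | methyl (2R)-3-hydroxy-2-{[(3R)-3-hydroxy-2,2-dimethylchroman-6-yl]methyl}-4-methoxy-5-oxo-2,5-dihydrofuran-2-carboxylate | COC(=O)[C@]1(Cc2ccc3c(c2)C[C@@H](O)C(C)(C)O3)OC(=O)C(OC)=C1O | intermediate
12 | methyl (2R)-2-{[(3R)-3-hydroxy-2,2-dimethylchroman-6-yl]methyl}-4-methoxy-5-oxo-3-(trifluoromethylsulfonyloxy)-2,5-dihydrofuran-2-carboxylate | COC(=O)[C@]1(Cc2ccc3c(c2)C[C@@H](O)C(C)(C)O3)OC(=O)C(OC)=C1OS(=O)(=O)C(F)(F)F | intermediate
13 | 1,2-bis(benzyloxy)-4-bromobenzene | Brc1ccc(OCc2ccccc2)c(OCc2ccccc2)c1 | starting material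
14 | 2-[3,4-bis(benzyloxy)phenyl]-4,4,5,5-tetramethyl-1,3,2-dioxaborolane | CC1(C)OB(OC1(C)C)c1ccc(OCc2ccccc2)c(OCc2ccccc2)c1 | intermediate
15 | methyl (2R)-3-[3,4-bis(benzyloxy)phenyl]-2-{[(3R)-3-hydroxy-2,2-dimethylchroman-6-yl]methyl}-4-methoxy-5-oxo-2,5-dihydrofuran-2-carboxylate | COC(=O)[C@]1(Cc2ccc3c(c2)C[C@@H](O)C(C)(C)O3)OC(=O)C(OC)=C1c1ccc(OCc2ccccc2)c(OCc2ccccc2)c1 | intermediate
16 | methyl (2R)-3-(3,4-dihydroxyphenyl)-2-{[(3R)-3-hydroxy-2,2-dimethylchroman-6-yl]methyl}-4-methoxy-5-oxo-2,5-dihydrofuran-2-carboxylate | COC(=O)[C@]1(Cc2ccc3c(c2)C[C@@H](O)C(C)(C)O3)OC(=O)C(OC)=C1c1ccc(O)c(O)c1 | target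

Total step count: 10. Longest linear sequence: 9 (steps 1 to 7, 9 and 10).

**Steps most likely to fail**

**Step 6.** Dehydrochlorination towards the benzylic CH2, Favorskii-type closure or transfer of chlorine to the enolate may outrun carboxylation, and partial ionisation at C5 would erode the configuration.
- The fallback uses known chemistry, sets out from 7 and comes back at 11. It takes O1 from a hydroxylation instead of from CO2.
- Enantioselective alpha-hydroxylation of 7 with an N-sulfonyloxaziridine under Cu(OTf)2/bis(oxazoline) catalysis should give methyl (2R)-2-hydroxy-2-{[(3R)-3-hydroxy-2,2-dimethylchroman-6-yl]methyl}-4-methoxy-3-oxobutanoate F1.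
- Methyl chloroformate, pyridine and DMAP convert both hydroxyl groups into carbonates, giving methyl (2R)-4-methoxy-2-(methoxycarbonyloxy)-2-{[(3R)-3-(methoxycarbonyloxy)-2,2-dimethylchroman-6-yl]methyl}-3-oxobutanoate F2.
- LiHMDS in THF at −78 to 0 °C forms the C3 enolate, which attacks the carbonate on the C5 oxygen in an intramolecular Claisen-type acylation. This gives methyl (2R)-3-hydroxy-4-methoxy-2-{[(3R)-3-(methoxycarbonyloxy)-2,2-dimethylchroman-6-yl]methyl}-5-oxo-2,5-dihydrofuran-2-carboxylate F3 with retention at C5.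
- K2CO3 in MeOH removes the remaining carbonate and returns 11.

**Step 5.** Facial selectivity may be poor, because the methyl ester is small and the extra methoxy donor can compete for the copper centre.
- The fallback sets out from 4 and 5 and comes back at 8. It creates the stereocentre by C–C instead of C–Cl bond formation.
- SO2Cl2 in CH2Cl2 at 0 °C turns 5 into methyl 2-chloro-4-methoxy-3-oxobutanoate F4.
- NaBH4 in MeOH reduces 4 to (3R)-6-(hydroxymethyl)-2,2-dimethylchroman-3-ol F5.
- An Appel reaction (CBr4, PPh3, CH2Cl2, 0 °C) on the primary benzylic alcohol gives (3R)-6-(bromomethyl)-2,2-dimethylchroman-3-ol F6, which is used crude.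
- Asymmetric phase-transfer alkylation of F4 with F6 should give 8. The conditions are a C2-symmetric binaphthyl-derived spiro quaternary ammonium bromide, aq. K2CO3 and toluene at −20 °C, with the catalyst enantiomer chosen for the (S)-chloride.

**Step 9.** Oxidative addition and transmetalation at the crowded C4 may be slow, so that hydrolysis of the triflate back to the tetronate takes over.
- The fallback sets out from 12 and 13 and comes back at 15. It replaces catalysis by a conjugate addition–elimination.
- Bromine–lithium exchange on 13 (t-BuLi, THF, −78 °C) and addition of CuBr·SMe2 (0.5 equiv) gives lithium bis[3,4-bis(benzyloxy)phenyl]cuprate F7.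
- F7 should add to C4 of 12 at −78 °C and expel triflate to give 15. One extra equivalent of the cuprate is sacrificed to the free hydroxyl group.

**Further compounds**
F1 | step 6 | methyl (2R)-2-hydroxy-2-{[(3R)-3-hydroxy-2,2-dimethylchroman-6-yl]methyl}-4-methoxy-3-oxobutanoate | COCC(=O)[C@](O)(Cc1ccc2c(c1)C[C@@H](O)C(C)(C)O2)C(=O)OC
F2 | step 6 | methyl (2R)-4-methoxy-2-(methoxycarbonyloxy)-2-{[(3R)-3-(methoxycarbonyloxy)-2,2-dimethylchroman-6-yl]methyl}-3-oxobutanoate | COCC(=O)[C@](OC(=O)OC)(Cc1ccc2c(c1)C[C@@H](OC(=O)OC)C(C)(C)O2)C(=O)OC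
F3 | step 6 | methyl (2R)-3-hydroxy-4-methoxy-2-{[(3R)-3-(methoxycarbonyloxy)-2,2-dimethylchroman-6-yl]methyl}-5-oxo-2,5-dihydrofuran-2-carboxylate | COC(=O)[C@]1(Cc2ccc3c(c2)C[C@@H](OC(=O)OC)C(C)(C)O3)OC(=O)C(OC)=C1O
F4 | step 5 | methyl 2-chloro-4-methoxy-3-oxobutanoate | COCC(=O)C(Cl)C(=O)OC
F5 | step 5 | (3R)-6-(hydroxymethyl)-2,2-dimethylchroman-3-ol | OCc1ccc2c(c1)C[C@@H](O)C(C)(C)O2
F6 | step 5 | (3R)-6-(bromomethyl)-2,2-dimethylchroman-3-ol | BrCc1ccc2c(c1)C[C@@H](O)C(C)(C)O2
F7 | step 9 | lithium bis[3,4-bis(benzyloxy)phenyl]cuprate | [Li+].[Cu-](c1ccc(OCc2ccccc2)c(OCc2ccccc2)c1)c1ccc(OCc2ccccc2)c(OCc2ccccc2)c1
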